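The unit for this flask is not the minute but the half-life of the product pair. The north run offers two ways to it, both through the gap between right-handed and left-handed product. Read as plain decay, the gap falls from 8.5 percentage points at 0.833 min to 4.2 points at 2.00 min, a half-life of 1.15 min. A balance reads differently. Between 0.500 min and 2.00 min left-handed product gains 16 points while left-handed substrate loses 3.2 points, so about 13 points crossed over from right-handed product. A mean gap of 7.1 points carrying that flow gives 0.293 min for the racemisation half-life, the time in which left-handed product <-> right-handed product by itself halves the gap. The decay figure is longer than the balance figure, and it is the one that cheats: right-handed product still rose by 5.5 points over its interval, so the gap was being refilled as it fell.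

| flask | left-handed substrate | right-handed substrate | partner | protic impurity | free catalyst | remark | time |
|---|---|---|---|---|---|---|---|
| west | 0.20 M | 0.20 M | 1.5 equiv | 0.060 M | 0.07 mol% | run made earlier |  |
| north | 0.20 M | 0.20 M | 1.5 equiv | 0.060 M | 0.11 mol% | run made earlier |  |
| flask | 0.20 M | 0.20 M | 1.50 equiv | 0.0600 M | 0.05 mol% |  | 5.0 min |

- west (time / min: left-handed product / %, right-handed product / %, left-handed substrate / %): 0.167: 1.1, 5.2, 48.8; 0.500: 5.2, 11.7, 48.7; 0.833: 8.4, 17.9, 47.5; 1.33: 12.9, 20.1, 46.8; 2.00: 17.9, 23.7, 46.1; 2.50: 23.4, 25.0, 46.1; 3.00: 21.9, 25.2, 42.6
- north (time / min: left-handed product / %, right-handed product / %, left-handed substrate / %): 0.167: 0.4, 7.6, 49.1; 0.500: 6.9, 16.2, 46.3; 0.833: 12.9, 21.4, 46.0; 1.33: 18.5, 24.9, 46.1; 2.00: 22.7, 26.9, 43.1; 2.50: 25.6, 27.0, 42.9; 3.00: 28.7, 27.7, 42.1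

(each reading ± 1 percentage point)

- free catalyst is single-handed; left-handed substrate and right-handed substrate are mirror images of each other, charged as a racemate, each of them at the stated concentration
- steps under discussion: free catalyst + right-handed substrate <-> catalyst intermediate B; partner + catalyst intermediate A -> free catalyst + left-handed product; free catalyst + left-handed substrate <-> catalyst intermediate A; partner + catalyst intermediate B -> free catalyst + right-handed product; 2 free catalyst <-> resting dimer; partner + protic impurity -> quenched reagent; left-handed product <-> right-handed product
- an excess is the difference of the two amounts in percent of their sum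
- an excess is below zero if the other one leads

- excess of left-handed product over right-handed product in the product at 30 s
- excess of left-handed product over right-handed product in the product at 5.0 min
- part of the left-handed substrate and right-handed substrate charged together that has reacted at 5.0 min

The new flask can now be counted. Its 30 s is 1.71 half-lives. Left-handed substrate accounts for 14.0 % of the north product at 3.00 min, which makes the feed's own excess −72.0 %. For a steady feed, mixing multiplies that by one minus e to the minus x, over x, with x the count times ln two. That factor is 0.586, and the size of the feed cancels, so the reckoning here gives −42.2 % at 30 s. Its 5.0 min is 17.1 half-lives, after which <0.001 % of any early gap stands. What remains is a quasi-steady gap, feed times 0.293 min over ln two. The west run's whole late output, 0.0550 min⁻¹ of the charge, taken as feed, holds 2.3 points, an excess of 4.94 % on that run's product.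

The forecast says −51 %, −0.5 % and 55 % ("Product is almost racemic"), and its early excess lies further from zero than the −42.2 % reckoned here.

The flask gives −48.3 %, −1.45 % and 51.2 %.

    free catalyst + right-handed substrate ⇌ catalyst intermediate B (K = 108 M⁻¹, k = 3370 M⁻¹ s⁻¹)
    partner + catalyst intermediate A → free catalyst + left-handed product (k = 147 M⁻¹ s⁻¹)
    free catalyst + left-handed substrate ⇌ catalyst intermediate A (K = 3.00 M⁻¹, k = 1130 M⁻¹ s⁻¹)
    partner + catalyst intermediate B → free catalyst + right-handed product (k = 66.9 M⁻¹ s⁻¹)
    2 free catalyst ⇌ resting dimer, settled at all times (K = 2000 M⁻¹)
    partner + protic impurity → quenched reagent (k = 0.222 M⁻¹ s⁻¹)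
    left-handed product ⇌ right-handed product (k = 0.0184 s⁻¹)

The early excess stands 6.1 points beyond the reckoned one, and the late excess is smaller than the reckoned 4.94 %. Counted on the reading of 0.293 min, this flask's 5.0 min holds 17.1 half-lives, and at that time right-handed product in this flask is still made 2.57 times faster than it is used up. A neighbour flask charged with 0.600 equiv of partner, its 5.0 min counted on the same reading as 17.1 half-lives, has 15.4 % reacted and stands at an excess of −1.84 %.

The readings are calculated from invented constants; scatter was added.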